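Numbering is that of the drimane skeleton: ring A = C1–C5 and C10, ring B = C5–C10, C11 on C9, chain C11–C12–C13=C14 onward.
Retrosynthesis: cut C11–C12 (C15 bicyclic bromide plus (2E,6E)-farnesyl bromide), then C9–C11 back to a C9 ketone, then the C2–C3 bond of ring A together with one C4 methyl, then the two C10 substituents (the C1–C2 arm and the methyl) back to (R)-carvone.
Enabling feature: C3 is a methylene next to the quaternary gem-dimethyl carbon C4, so C3=C4(CH3) can be the isopropenyl group that carvone already carries on C5; when C3 adds to a C2 aldehyde hung from C10, the charge lands on tertiary C4, which then takes its second methyl from aluminium.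
Forward: ring B is carvone itself (C8 methyl, C7=C8, C9 carbonyl); C10 is alkylated twice, ring A is closed through C2–C3, C2 is deoxygenated, the C9 carbonyl becomes C9=C11 and then C9H–C11H2, and the farnesyl chain is joined last.
Stereochemistry: C5 comes from (R)-carvone, C10 from alkylation anti to the isopropenyl group, C9 from hydroboration anti to the axial C10 methyl, and both E alkenes from (2E,6E)-farnesyl bromide.

Key step: step 5

Assumption: (R)-(−)-carvone and (2E,6E)-farnesyl bromide are taken as commercial; the epimers at C6 of 3 and at the carbinol carbons of 6, 8, 9 and 10 are carried as mixtures because these centres are erased later.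

Step 1
Reactants: 1 (R)-(−)-carvone
Product: 3 (5R)-2,6-dimethyl-5-(prop-1-en-2-yl)cyclohex-2-en-1-one (6-methylcarvone; C6 epimers), via lithium dienolate 2 (not isolated)
Conditions: LiN(iPr)2 (1.1 equiv), THF, −78 °C; MeI, −78 to 0 °C
Reagents that add atoms: lithium diisopropylamide CC(C)N([Li])C(C)C (lithium, in 2 only); iodomethane CI
Why: kinetic deprotonation of the cross-conjugated enone at the α′ carbon (future C10) and C-methylation of the dienolate (enolate alkylation) should install the C10 methyl, the new centre being planarised again in step 2.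

Step 2
Reactants: 3 6-methylcarvone
Product: 5 methyl 2-[(1S,6S)-1,3-dimethyl-2-oxo-6-(prop-1-en-2-yl)cyclohex-3-en-1-yl]acetate, via lithium dienolate 4 (not isolated)
Conditions: LiN(iPr)2 (1.2 equiv), THF, −78 to 0 °C; BrCH2CO2Me, DMPU, −78 °C to rt
Reagents that add atoms: lithium diisopropylamide CC(C)N([Li])C(C)C (lithium, in 4 only); methyl bromoacetate COC(=O)CBr
Why: enolate alkylation in which the tetrasubstituted α′-enolate is attacked on the face anti to the adjacent C5 isopropenyl group (1,2-induction), so the CH2CO2Me arm (future C1–C2) should end trans to C4 and the C10 methyl cis to it, which is the trans-decalin relationship.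

Step 3
Reactants: 5 keto ester
Product: 6 2-[(1S,6S)-2-hydroxy-1,3-dimethyl-6-(prop-1-en-2-yl)cyclohex-3-en-1-yl]ethan-1-ol (carbinol epimers)
Conditions: iBu2AlH (5 equiv), CH2Cl2, −78 to 0 °C; aq. KNaC4H4O6
Reagents that add atoms: none
Why: hydride reduction takes the ester to the primary alcohol and, by 1,2-addition, the enone to the allylic alcohol, whose configuration does not matter because step 4 reoxidises it.

Step 4
Reactants: 6 diol
Product: 7 2-[(1S,6S)-1,3-dimethyl-2-oxo-6-(prop-1-en-2-yl)cyclohex-3-en-1-yl]acetaldehyde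
Conditions: (COCl)2, DMSO, CH2Cl2, −78 °C; Et3N, −78 to 0 °C
Reagents that add atoms: none
Why: Swern oxidation activates both hydroxyls before any carbonyl is formed, so the enone and the aldehyde should arise together without a hydroxy aldehyde that could close to a lactol and over-oxidise to a lactone.

Step 5
Reactants: 7 keto aldehyde
Product: 9 (4aS,8aS)-7-hydroxy-2,5,5,8a-tetramethyl-4a,5,6,7,8,8a-hexahydronaphthalen-1(4H)-one (C7 epimers), via chloro alkoxide 8 (not isolated)
Conditions: MeAlCl2 (2.2 equiv), CH2Cl2, −78 °C; then Me3Al (3 equiv), −78 to −30 °C; aq. KNaC4H4O6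
Reagents that add atoms: methylaluminium dichloride C[Al](Cl)Cl (chlorine and aluminium, in 8 only); trimethylaluminium C[Al](C)C
Why: Proposed new method: MeAlCl2 activates the aldehyde carbon C2, the terminal carbon C3 of the isopropenyl group adds to it, and the tertiary C4 cation of the zwitterion takes chloride from the aluminate to give 8; Me3Al then re-ionises this tertiary chloride and the ion pair should collapse by methyl transfer from aluminium to C4, so that the C2–C3 bond, ring A and the gem-dimethyl carbon arise in one flask. The closest known reaction types are the alkylaluminium halide-induced type 2 Prins/carbonyl-ene cyclisation of 5-methylhex-5-enal-type carbonyl compounds and the methylation of tertiary alkyl chlorides by Me3Al. Ring A closes in a 6-endo-trig mode at the C3=C4 alkene (exo at the carbonyl) through a chair in which the C1 and C4 arms are both equatorial on ring B, so the trans ring fusion already fixed at C5 and C10 is carried over unchanged. The only new stereocentre that survives work-up is the C2 carbinol, which is not controlled and is deleted in steps 6 and 7, while C4 is not stereogenic once it bears two methyls. The step needs closure at the aldehyde and not at the C9 ketone, which the higher electrophilicity of the aldehyde and the hindered, conjugated position of the ketone next to quaternary C10 should secure, and it needs methyl capture at C4 in preference to proton loss from the C4 methyl, C3 or C5, which is favoured by storing the cation as the chloride at −78 °C and by having Me3Al as the only nucleophile when it is re-ionised.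

Step 6
Reactants: 9 hydroxy enone
Product: 10 O-[(4aS,8aS)-4,4,7,8a-tetramethyl-8-oxo-1,2,3,4,4a,5,8,8a-octahydronaphthalen-2-yl] 1H-imidazole-1-carbothioate (C2 epimers)
Conditions: 1,1′-thiocarbonyldiimidazole, DMAP (cat.), ClCH2CH2Cl, 70 °C
Reagents that add atoms: 1,1′-thiocarbonyldiimidazole S=C(n1ccnc1)n1ccnc1
Why: thioacylation of the secondary C2 alcohol under neutral conditions gives the radical-labile thiocarbonyl ester (first half of the Barton–McCombie deoxygenation) and should leave the enone untouched.

Step 7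
Reactants: 10 thiocarbonyl ester
Product: 11 (4aS,8aS)-2,5,5,8a-tetramethyl-4a,5,6,7,8,8a-hexahydronaphthalen-1(4H)-one
Conditions: Bu3SnH, AIBN (cat.), toluene, 100 °C
Reagents that add atoms: none
Why: Barton–McCombie deoxygenation, in which the stannyl radical adds to the thiocarbonyl sulfur, the C2–O bond fragments and the secondary C2 radical takes hydrogen from Bu3SnH, should turn C2 into the ring A methylene.

Step 8
Reactants: 11 bicyclic enone
Product: 12 (4aS,8aS)-2,5,5,8a-tetramethyl-1-methylidene-1,4,4a,5,6,7,8,8a-octahydronaphthalene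
Conditions: Ph3PCH3Br, KOtBu, toluene, 90 °C
Reagents that add atoms: methyltriphenylphosphonium bromide C[P+](c1ccccc1)(c1ccccc1)c1ccccc1.[Br-]
Why: Wittig methylenation of the C9 carbonyl, which cannot enolise toward quaternary C10, should give the exocyclic C9=C11 alkene conjugated with C7=C8.

Step 9
Reactants: 12 diene
Product: 14 drimenol [(1S,4aS,8aS)-2,5,5,8a-tetramethyl-1,4,4a,5,6,7,8,8a-octahydronaphthalen-1-yl]methanol, via B-alkyl-9-BBN borane 13 (not isolated)
Conditions: 9-BBN, THF, 0 °C to rt; NaOH, H2O2, 0 °C to rt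
Reagents that add atoms: 9-borabicyclo[3.3.1]nonane B1C2CCCC1CCC2 (boron, in 13 only); hydrogen peroxide OO
Why: hydroboration–oxidation in which 9-BBN should add only to the 1,1-disubstituted exocyclic alkene with boron on terminal C11 and deliver hydrogen to C9 from the α face, anti to the axial C10 methyl, which sets C9 (H α, C11 β and equatorial) before oxidation with retention.

Step 10
Reactants: 14 drimenol
Product: 15 (1S,4aS,8aS)-1-(bromomethyl)-2,5,5,8a-tetramethyl-1,4,4a,5,6,7,8,8a-octahydronaphthalene
Conditions: CBr4, PPh3, CH2Cl2, 0 °C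
Reagents that add atoms: tetrabromomethane BrC(Br)(Br)Br
Why: the Appel reaction displaces the primary alkoxyphosphonium group by bromide at C11 and should leave C9 and the C7=C8 alkene untouched.

Step 11
Reactants: 15 bicyclic bromide; 16 (2E,6E)-farnesyl bromide
Product: 18 α-polypodatetraene (target), via Grignard reagent 17 (not isolated)
Conditions: Mg, THF, 50 °C; then 16, Li2CuCl4 (3 mol%), THF, −40 to 0 °C
Reagents that add atoms: magnesium [Mg] (in 17 only)
Why: copper-catalysed Grignard–allylic halide coupling in which the primary alkylmagnesium should displace bromide at C1 of the farnesyl unit in the SN2 (α) sense, favoured because the γ carbon is fully substituted, so the C11–C12 bond forms with both E alkenes and the three ring stereocentres unchanged.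

Compound list
1 | (R)-(−)-carvone, (5R)-2-methyl-5-(prop-1-en-2-yl)cyclohex-2-en-1-one | O=C1C(C)=CC[C@@H](C(C)=C)C1 | starting material
2 | lithium (3R)-6-methyl-3-(prop-1-en-2-yl)cyclohexa-1,5-dien-1-olate (α′-dienolate of 1) | [Li]OC1=C[C@H](C(C)=C)CC=C1C | intermediate (not isolated)
3 | (5R)-2,6-dimethyl-5-(prop-1-en-2-yl)cyclohex-2-en-1-one (C6 epimers) | O=C1C(C)=CC[C@@H](C(C)=C)C1C | intermediate
4 | lithium (3S)-2,6-dimethyl-3-(prop-1-en-2-yl)cyclohexa-1,5-dien-1-olate (α′-dienolate of 3) | [Li]OC1=C(C)[C@H](C(C)=C)CC=C1C | intermediate (not isolated)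
5 | methyl 2-[(1S,6S)-1,3-dimethyl-2-oxo-6-(prop-1-en-2-yl)cyclohex-3-en-1-yl]acetate | O=C1C(C)=CC[C@@H](C(C)=C)[C@]1(C)CC(=O)OC | intermediate
6 | 2-[(1S,6S)-2-hydroxy-1,3-dimethyl-6-(prop-1-en-2-yl)cyclohex-3-en-1-yl]ethan-1-ol (ring carbinol epimers) | OC1C(C)=CC[C@@H](C(C)=C)[C@]1(C)CCO | intermediate
7 | 2-[(1S,6S)-1,3-dimethyl-2-oxo-6-(prop-1-en-2-yl)cyclohex-3-en-1-yl]acetaldehyde | O=C1C(C)=CC[C@@H](C(C)=C)[C@]1(C)CC=O | intermediate
8 | chloro(methyl)aluminium alkoxide of (4aR,8aS)-5-chloro-7-hydroxy-2,5,8a-trimethyl-4a,5,6,7,8,8a-hexahydronaphthalen-1(4H)-one (trans-fused; configurations at the chloride and carbinol carbons not defined) | O=C1C(C)=CC[C@H]2C(C)(Cl)CC(O[Al](C)Cl)C[C@]12C | intermediate (not isolated)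
9 | (4aS,8aS)-7-hydroxy-2,5,5,8a-tetramethyl-4a,5,6,7,8,8a-hexahydronaphthalen-1(4H)-one (C7 epimers) | O=C1C(C)=CC[C@H]2C(C)(C)CC(O)C[C@]12C | intermediate
10 | O-[(4aS,8aS)-4,4,7,8a-tetramethyl-8-oxo-1,2,3,4,4a,5,8,8a-octahydronaphthalen-2-yl] 1H-imidazole-1-carbothioate (C2 epimers) | O=C1C(C)=CC[C@H]2C(C)(C)CC(OC(=S)n3ccnc3)C[C@]12C | intermediate
11 | (4aS,8aS)-2,5,5,8a-tetramethyl-4a,5,6,7,8,8a-hexahydronaphthalen-1(4H)-one | O=C1C(C)=CC[C@H]2C(C)(C)CCC[C@]12C | intermediate
12 | (4aS,8aS)-2,5,5,8a-tetramethyl-1-methylidene-1,4,4a,5,6,7,8,8a-octahydronaphthalene (drima-7,9(11)-diene) | C=C1C(C)=CC[C@H]2C(C)(C)CCC[C@]12C | intermediate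
13 | 9-{[(1S,4aS,8aR)-2,5,5,8a-tetramethyl-1,4,4a,5,6,7,8,8a-octahydronaphthalen-1-yl]methyl}-9-borabicyclo[3.3.1]nonane | C(B1C2CCCC1CCC2)[C@H]1C(C)=CC[C@H]2C(C)(C)CCC[C@]12C | intermediate (not isolated)
14 | drimenol, [(1S,4aS,8aS)-2,5,5,8a-tetramethyl-1,4,4a,5,6,7,8,8a-octahydronaphthalen-1-yl]methanol | OC[C@H]1C(C)=CC[C@H]2C(C)(C)CCC[C@]12C | intermediate
15 | (1S,4aS,8aS)-1-(bromomethyl)-2,5,5,8a-tetramethyl-1,4,4a,5,6,7,8,8a-octahydronaphthalene | BrC[C@H]1C(C)=CC[C@H]2C(C)(C)CCC[C@]12C | intermediate
16 | (2E,6E)-farnesyl bromide, (2E,6E)-1-bromo-3,7,11-trimethyldodeca-2,6,10-triene | CC(C)=CCC/C(C)=C/CC/C(C)=C/CBr | starting material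
17 | {[(1S,4aS,8aS)-2,5,5,8a-tetramethyl-1,4,4a,5,6,7,8,8a-octahydronaphthalen-1-yl]methyl}magnesium bromide | Br[Mg]C[C@H]1C(C)=CC[C@H]2C(C)(C)CCC[C@]12C | intermediate (not isolated)
18 | α-polypodatetraene, (1S,4aS,8aS)-2,5,5,8a-tetramethyl-1-[(3E,7E)-4,8,12-trimethyltrideca-3,7,11-trien-1-yl]-1,4,4a,5,6,7,8,8a-octahydronaphthalene | CC(C)=CCC/C(C)=C/CC/C(C)=C/CC[C@H]1C(C)=CC[C@H]2C(C)(C)CCC[C@]12C | target

Total step count: 11. Longest linear sequence: 11 steps from 1 (16 is commercial and enters in step 11).

Steps most likely to fail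

Step 5 (proposed new method). The process at risk is the discharge of the C4 cation: loss of a proton from the C4 methyl (ene-type collapse), a 1,2-hydride shift from C5, or retro-Prins reopening followed by methyl addition to the freed aldehyde may outrun methyl capture at C4. The fallback uses known chemistry, sets out from 7 and returns at 9. Me2AlCl (1.5 equiv, CH2Cl2, −78 to 0 °C) should bring about the established type 2 carbonyl-ene cyclisation, which forms the same C2–C3 bond but discharges C4 by proton transfer to oxygen, to give (4aS,8aS)-7-hydroxy-2,8a-dimethyl-5-methylidene-4a,5,6,7,8,8a-hexahydronaphthalen-1(4H)-one F1. Its C4=CH2 bond is then hydromethylated in the Markovnikov sense by iron-hydride hydrogen-atom transfer (Fe(acac)3, PhSiH3, CH2O, n-C8H17SO2NHNH2, THF/MeOH, rt). The tertiary C4 radical adds to the formaldehyde sulfonylhydrazone to give N′-{[(4aS,8aS)-3-hydroxy-1,4a,6-trimethyl-5-oxo-1,2,3,4,4a,5,8,8a-octahydronaphthalen-1-yl]methyl}octane-1-sulfonohydrazide F2, which on warming in MeOH (60 °C) should lose sulfinate and N2 and leave the second C4 methyl of 9.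

Step 8. Slow addition of the ylide to the hindered, conjugated C9 carbonyl and competing γ-deprotonation with deconjugation may stall the olefination. The fallback sets out from 11 and returns at 12. Me3SiCH2Li (THF, 0 °C), a small and strongly nucleophilic carbanion, should add to the C9 carbonyl to give (4aS,8aS)-2,5,5,8a-tetramethyl-1-[(trimethylsilyl)methyl]-1,4,4a,5,6,7,8,8a-octahydronaphthalen-1-ol F3. KH (THF, 50 °C) then effects Peterson elimination, which can only place the new alkene between C9 and C11.

Step 11. SN2′ attack at the γ carbon of the farnesyl unit and halogen–metal exchange with homocoupling may erode the regiochemistry of the C11–C12 bond formation. The fallback sets out from 15 and 16 and returns at 18. Bromide 16 and PhSO2Na (DMF, rt) should give {[(2E,6E)-3,7,11-trimethyldodeca-2,6,10-trien-1-yl]sulfonyl}benzene F4. Its α-lithio derivative (nBuLi, THF/HMPA, −78 °C) is alkylated with 15 (NaI, −78 °C to rt) to give (1S,4aS,8aS)-2,5,5,8a-tetramethyl-1-[(3E,7E)-4,8,12-trimethyl-2-(phenylsulfonyl)trideca-3,7,11-trien-1-yl]-1,4,4a,5,6,7,8,8a-octahydronaphthalene F5 (sulfone-carbon epimers). Reductive removal of the allylic sulfone (PdCl2(dppp) cat., LiEt3BH, THF, 0 °C) should deliver hydride to the less substituted allyl terminus C12 and keep the C13=C14 alkene E.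

Further compounds
F1 | step 5 | (4aS,8aS)-7-hydroxy-2,8a-dimethyl-5-methylidene-4a,5,6,7,8,8a-hexahydronaphthalen-1(4H)-one (C7 epimers) | O=C1C(C)=CC[C@H]2C(=C)CC(O)C[C@]12C
F2 | step 5 | N′-{[(4aS,8aS)-3-hydroxy-1,4a,6-trimethyl-5-oxo-1,2,3,4,4a,5,8,8a-octahydronaphthalen-1-yl]methyl}octane-1-sulfonohydrazide | O=C1C(C)=CC[C@H]2C(C)(CNNS(=O)(=O)CCCCCCCC)CC(O)C[C@]12C
F3 | step 8 | (4aS,8aS)-2,5,5,8a-tetramethyl-1-[(trimethylsilyl)methyl]-1,4,4a,5,6,7,8,8a-octahydronaphthalen-1-ol (C1 configuration not defined) | C[Si](C)(C)CC1(O)C(C)=CC[C@H]2C(C)(C)CCC[C@]12C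
F4 | step 11 | {[(2E,6E)-3,7,11-trimethyldodeca-2,6,10-trien-1-yl]sulfonyl}benzene | CC(C)=CCC/C(C)=C/CC/C(C)=C/CS(=O)(=O)c1ccccc1
F5 | step 11 | (1S,4aS,8aS)-2,5,5,8a-tetramethyl-1-[(3E,7E)-4,8,12-trimethyl-2-(phenylsulfonyl)trideca-3,7,11-trien-1-yl]-1,4,4a,5,6,7,8,8a-octahydronaphthalene (sulfone-carbon epimers) | CC(C)=CCC/C(C)=C/CC/C(C)=C/C(C[C@H]1C(C)=CC[C@H]2C(C)(C)CCC[C@]12C)S(=O)(=O)c1ccccc1
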